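**Retrosynthetic overview**
1. Target 14 ⇐ acetonide 13 (diol released last) ⇐ tetra-aldehyde 12, by a twofold catalyst-controlled desymmetrising aldol condensation with acetaldehyde that sets both side-chain stereocentres and both (E)-enals.
2. 12 ⇐ bis(cyclopent-3-enylacetate) 10 (ozonolysis) ⇐ diol 8 + commercial acid 9 (double Mitsunobu, inversion at the ring carbinol).
3. 8 ⇐ enone 3: anti radical hydroxymethylation, α-epimerisation, cis-selective ketone reduction, malonate → 1,3-diol, acetonide.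
4. 3 ⇐ 2-methylcyclopent-2-enone 1 + bromomalonate 2 by photo-organocatalytic γ-alkylation (first stereocentre).
5. Rings: the cyclopentane is bought with 1; the only ring closed is the protecting 1,3-dioxane (step 4), opened again in step 8.

Steps 1 and 7 are proposed new reactions; the catalyst in each is used as the enantiomer or pseudo-enantiomer that delivers the drawn configuration.

**Route**

Step 1
Reactants: 1 2-methylcyclopent-2-en-1-one; 2 dimethyl 2-bromomalonate
Product: 3 dimethyl 2-[(1R)-3-methyl-4-oxocyclopent-2-en-1-yl]malonate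
Conditions: 9-amino-9-deoxy-epi-quinine or 9-amino-9-deoxy-epi-quinidine (20 mol%, whichever gives (R)-3), TFA (40 mol%), NaOAc (2 equiv), 1 (3 equiv), toluene, 400 nm LED, 25 °C
Reagents that add atoms: none
Why: Proposed new method: the cinchona primary amine condenses with 1 to the linear dienamine (a 1-aminocyclopentadiene) whose photoexcitation or EDA complex with 2 releases the electrophilic malonyl radical, which adds to the free γ-terminus (the α-carbon is blocked by the methyl group) on the face left open by the quinoline/quinuclidine unit, and the resulting α-amino allyl radical reduces 2 to carry the chain, so the C–C bond and the (R) centre are formed together; the closest known reactions are the photo-organocatalytic α-alkylation of cyclic ketones and the γ-alkylation of enals with bromomalonates through enamines and dienamines.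

Step 2
Reactants: 3 dimethyl 2-[(1R)-3-methyl-4-oxocyclopent-2-en-1-yl]malonate
Product: 5 dimethyl 2-[(1R,2S,3R)-2-(hydroxymethyl)-3-methyl-4-oxocyclopentyl]malonate, via C3-epimeric hydroxymethyl adducts 4 (not isolated)
Conditions: benzophenone (0.3 equiv), MeOH, hν 350 nm, 15 °C; then K2CO3 (0.2 equiv), MeOH, 0 °C to rt
Reagents that add atoms: methanol CO
Why: Photochemical Giese-type radical conjugate addition, in which the hydroxymethyl radical (H-abstraction from methanol by triplet benzophenone) adds to the enone β-carbon anti to the neighbouring malonyl group (sets C2 trans), and base equilibration of the α-methyl ketone then places the methyl trans to the new CH2OH (thermodynamic C3).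

Step 3
Reactants: 5 dimethyl 2-[(1R,2S,3R)-2-(hydroxymethyl)-3-methyl-4-oxocyclopentyl]malonate
Product: 7 2-[(1R,2S,3R,4S)-4-hydroxy-2-(hydroxymethyl)-3-methylcyclopentyl]propane-1,3-diol, via hydroxy diester 6 (not isolated)
Conditions: L-Selectride (3.3 equiv), THF, −78 °C; then LiAlH4 (4 equiv), −78 °C to 40 °C; Rochelle salt work-up
Reagents that add atoms: none
Why: Diastereoselective ketone reduction followed by ester reduction, in which the bulky borohydride attacks anti to the adjacent α-methyl group (the face also free of the C1 substituent) to give the alcohol cis to the methyl (4S), and LiAlH4 then reduces both malonate esters to the 1,3-diol.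

Step 4
Reactants: 7 2-[(1R,2S,3R,4S)-4-hydroxy-2-(hydroxymethyl)-3-methylcyclopentyl]propane-1,3-diol
Product: 8 (1S,2R,3S,4R)-4-(2,2-dimethyl-1,3-dioxan-5-yl)-3-(hydroxymethyl)-2-methylcyclopentan-1-ol
Conditions: 2,2-dimethoxypropane (1.3 equiv), PPTS (5 mol%), DMF, 0 °C to rt
Reagents that add atoms: 2,2-dimethoxypropane COC(C)(C)OC
Why: Selective acetonide formation, because only the 2-substituted propane-1,3-diol can close a six-membered 1,3-dioxane while every other hydroxyl pair would need a 7- or 8-membered acetal, so the ring-CH2OH and the ring OH stay free.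

Step 5
Reactants: 8 (1S,2R,3S,4R)-4-(2,2-dimethyl-1,3-dioxan-5-yl)-3-(hydroxymethyl)-2-methylcyclopentan-1-ol; 9 2-(cyclopent-3-en-1-yl)acetic acid
Product: 10 [(1S,2R,3R,5R)-3-{[2-(cyclopent-3-en-1-yl)acetyl]oxy}-5-(2,2-dimethyl-1,3-dioxan-5-yl)-2-methylcyclopentyl]methyl 2-(cyclopent-3-en-1-yl)acetate
Conditions: 9 (2.6 equiv), PPh3 (3 equiv), DIAD (3 equiv), THF, 0 °C to rt
Reagents that add atoms: none
Why: Double Mitsunobu esterification, which acylates the primary alcohol and displaces the secondary alkoxyphosphonium by carboxylate in SN2 fashion, inverting the (S)-carbinol (OH cis to methyl) to the required (R)-ester trans to the methyl group.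

Step 6
Reactants: 10 [(1S,2R,3R,5R)-3-{[2-(cyclopent-3-en-1-yl)acetyl]oxy}-5-(2,2-dimethyl-1,3-dioxan-5-yl)-2-methylcyclopentyl]methyl 2-(cyclopent-3-en-1-yl)acetate
Product: 12 [(1S,2R,3R,5R)-5-(2,2-dimethyl-1,3-dioxan-5-yl)-2-methyl-3-{[5-oxo-3-(2-oxoethyl)pentanoyl]oxy}cyclopentyl]methyl 5-oxo-3-(2-oxoethyl)pentanoate, via bis-ozonide 11 (not isolated)
Conditions: O3, CH2Cl2, −78 °C; then PPh3 (2.5 equiv), −78 °C to rt; used crude
Reagents that add atoms: ozone [O-][O+]=O
Why: Ozonolysis with reductive work-up (Criegee mechanism) cleaves the two symmetric ring alkenes, the only C=C bonds present, so that each acyl group becomes a prochiral 3-substituted glutaraldehyde and no stereocentre is touched.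

Step 7
Reactants: 12 [(1S,2R,3R,5R)-5-(2,2-dimethyl-1,3-dioxan-5-yl)-2-methyl-3-{[5-oxo-3-(2-oxoethyl)pentanoyl]oxy}cyclopentyl]methyl 5-oxo-3-(2-oxoethyl)pentanoate
Product: 13 [(1S,2R,3R,5R)-5-(2,2-dimethyl-1,3-dioxan-5-yl)-3-{[(3S,4E)-4-formyl-3-(2-oxoethyl)hex-4-enoyl]oxy}-2-methylcyclopentyl]methyl (3S,4E)-4-formyl-3-(2-oxoethyl)hex-4-enoate
Conditions: acetaldehyde (6 equiv, slow addition), 2-[diphenyl(trimethylsilyloxy)methyl]pyrrolidine (30 mol%, enantiomer chosen for the side-chain configuration of 13), PhCO2H (30 mol%), CHCl3, 4 °C; stopped at one condensation per glutaraldehyde unit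
Reagents that add atoms: acetaldehyde CC=O
Why: Proposed new method: the amine forms an enamine reversibly with either diastereotopic formylmethyl arm (Curtin–Hammett), the enamine adds to acetaldehyde on the face away from the diphenyl(silyloxy)methyl group while A(1,3) strain holds the β-H in the enamine plane, so only the arm that keeps the larger ester-bearing branch anti to the incoming aldehyde reacts fast, and acid-promoted dehydration through the iminium gives the (E)-2-ethylidene aldehyde, which sets the (S) centre and the C=C bond of each acyl group (any product from the wrong arm still carries the fast arm and is drained to the bis-ethylidene by-product); the closest known reactions are amine-catalysed desymmetrising aldol reactions of prochiral dicarbonyl compounds (Hajos–Parrish type, 4-substituted cyclohexanones) and amine/acid-catalysed cross-aldol condensation of aldehydes with acetaldehyde.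

Step 8
Reactants: 13 [(1S,2R,3R,5R)-5-(2,2-dimethyl-1,3-dioxan-5-yl)-3-{[(3S,4E)-4-formyl-3-(2-oxoethyl)hex-4-enoyl]oxy}-2-methylcyclopentyl]methyl (3S,4E)-4-formyl-3-(2-oxoethyl)hex-4-enoate
Product: 14 {(1S,2R,3R,5R)-5-(1,3-dihydroxypropan-2-yl)-3-{[(3S,4E)-4-formyl-3-(2-oxoethyl)hex-4-enoyl]oxy}-2-methylcyclopentyl}methyl (3S,4E)-4-formyl-3-(2-oxoethyl)hex-4-enoate
Conditions: AcOH/THF/H2O (3:1:1), rt, dilute
Reagents that add atoms: none
Why: Mild acid-catalysed hydrolysis of the 1,3-dioxane acetonide, chosen to be gentle enough that the esters, enals and aldehydes are left untouched, releases the 1,3-diol without affecting any stereocentre.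

**Compound list**
1 | 2-methylcyclopent-2-en-1-one | CC1=CCCC1=O | starting material
2 | dimethyl 2-bromomalonate | COC(=O)C(Br)C(=O)OC | starting material
3 | dimethyl 2-[(1R)-3-methyl-4-oxocyclopent-2-en-1-yl]malonate | COC(=O)C(C(=O)OC)[C@H]1C=C(C)C(=O)C1 | intermediate
4 | dimethyl 2-[(1R,2S,3RS)-2-(hydroxymethyl)-3-methyl-4-oxocyclopentyl]malonate (C3 epimers) | OC[C@@H]1C(C)C(=O)C[C@H]1C(C(=O)OC)C(=O)OC | intermediate
5 | dimethyl 2-[(1R,2S,3R)-2-(hydroxymethyl)-3-methyl-4-oxocyclopentyl]malonate | OC[C@@H]1[C@@H](C)C(=O)C[C@H]1C(C(=O)OC)C(=O)OC | intermediate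
6 | dimethyl 2-[(1R,2S,3R,4S)-4-hydroxy-2-(hydroxymethyl)-3-methylcyclopentyl]malonate | OC[C@@H]1[C@@H](C)[C@@H](O)C[C@H]1C(C(=O)OC)C(=O)OC | intermediate
7 | 2-[(1R,2S,3R,4S)-4-hydroxy-2-(hydroxymethyl)-3-methylcyclopentyl]propane-1,3-diol | OC[C@@H]1[C@@H](C)[C@@H](O)C[C@H]1C(CO)CO | intermediate
8 | (1S,2R,3S,4R)-4-(2,2-dimethyl-1,3-dioxan-5-yl)-3-(hydroxymethyl)-2-methylcyclopentan-1-ol | OC[C@@H]1[C@@H](C)[C@@H](O)C[C@H]1C2COC(C)(C)OC2 | intermediate
9 | 2-(cyclopent-3-en-1-yl)acetic acid | OC(=O)CC1CC=CC1 | starting material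
10 | [(1S,2R,3R,5R)-3-{[2-(cyclopent-3-en-1-yl)acetyl]oxy}-5-(2,2-dimethyl-1,3-dioxan-5-yl)-2-methylcyclopentyl]methyl 2-(cyclopent-3-en-1-yl)acetate | O=C(CC1CC=CC1)OC[C@@H]2[C@@H](C)[C@H](OC(=O)CC3CC=CC3)C[C@H]2C4COC(C)(C)OC4 | intermediate
11 | [(1S,2R,3R,5R)-5-(2,2-dimethyl-1,3-dioxan-5-yl)-2-methyl-3-{[2-(6,7,8-trioxabicyclo[3.2.1]octan-3-yl)acetyl]oxy}cyclopentyl]methyl 2-(6,7,8-trioxabicyclo[3.2.1]octan-3-yl)acetate (bis-ozonide) | O=C(CC1CC2OOC(C1)O2)OC[C@@H]3[C@@H](C)[C@H](OC(=O)CC4CC5OOC(C4)O5)C[C@H]3C6COC(C)(C)OC6 | intermediate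
12 | [(1S,2R,3R,5R)-5-(2,2-dimethyl-1,3-dioxan-5-yl)-2-methyl-3-{[5-oxo-3-(2-oxoethyl)pentanoyl]oxy}cyclopentyl]methyl 5-oxo-3-(2-oxoethyl)pentanoate | O=CCC(CC=O)CC(=O)OC[C@@H]1[C@@H](C)[C@H](OC(=O)CC(CC=O)CC=O)C[C@H]1C2COC(C)(C)OC2 | intermediate
13 | [(1S,2R,3R,5R)-5-(2,2-dimethyl-1,3-dioxan-5-yl)-3-{[(3S,4E)-4-formyl-3-(2-oxoethyl)hex-4-enoyl]oxy}-2-methylcyclopentyl]methyl (3S,4E)-4-formyl-3-(2-oxoethyl)hex-4-enoate | C/C=C(/C=O)[C@@H](CC=O)CC(=O)OC[C@@H]1[C@@H](C)[C@H](OC(=O)C[C@H](CC=O)/C(C=O)=C\C)C[C@H]1C2COC(C)(C)OC2 | intermediate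
14 | {(1S,2R,3R,5R)-5-(1,3-dihydroxypropan-2-yl)-3-{[(3S,4E)-4-formyl-3-(2-oxoethyl)hex-4-enoyl]oxy}-2-methylcyclopentyl}methyl (3S,4E)-4-formyl-3-(2-oxoethyl)hex-4-enoate | C/C=C(/C=O)[C@@H](CC=O)CC(=O)OC[C@@H]1[C@@H](C)[C@H](OC(=O)C[C@H](CC=O)/C(C=O)=C\C)C[C@H]1C(CO)CO | target

**Step count and risks**

Total step count: 8. Longest linear sequence: 8 (1 → 14); acid 9 is bought.

The three steps most likely to fail:

Step 1 (proposed γ-alkylation). The cross-conjugated dienamine could give α′-alkylation instead, the aminocyclopentadiene may dimerise, and 3 could lose ee if its dienamine re-forms. The fallback uses known chemistry, does not start from a numbered compound (it replaces 1 and 2) and comes back at 3. Commercial dimethyl malonate (COC(=O)CC(=O)OC) and (2E,4E)-hexa-2,4-dienal (C/C=C/C=C/C=O) undergo the established iminium-catalysed malonate Michael addition ((R)-2-{bis[3,5-bis(trifluoromethyl)phenyl](trimethylsilyloxy)methyl}pyrrolidine, PhCO2H, EtOH, 0 °C, 1,4-addition) to give dimethyl 2-[(3R,4E)-1-oxohex-4-en-3-yl]malonate F1. Cationic Rh(I)-catalysed intramolecular alkene hydroacylation ([Rh(dppe)]ClO4, CH2Cl2) closes the ring to dimethyl 2-[(1S,3RS)-3-methyl-4-oxocyclopentyl]malonate F2. IBX dehydrogenation (DMSO, 70 °C) on the methyl-bearing side of the ketone then gives 3.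

Step 5 (double Mitsunobu with inversion at a hindered cis-2-methylcyclopentanol). Elimination or incomplete inversion is possible. The fallback sets out from 8 and comes back at 10, replacing the redox condensation by sulfonate displacement. Selective acylation of the primary alcohol with 9 (1.05 equiv, EDC, DMAP, CH2Cl2, 0 °C) gives [(1S,2R,3S,5R)-5-(2,2-dimethyl-1,3-dioxan-5-yl)-3-hydroxy-2-methylcyclopentyl]methyl 2-(cyclopent-3-en-1-yl)acetate F3. Mesylation (MsCl, Et3N) gives [(1S,2R,3S,5R)-5-(2,2-dimethyl-1,3-dioxan-5-yl)-2-methyl-3-(methylsulfonyloxy)cyclopentyl]methyl 2-(cyclopent-3-en-1-yl)acetate F4. SN2 displacement with the caesium salt of 9 (Cs2CO3, 18-crown-6, toluene/DMF, 80 °C) inverts the centre and gives 10.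

Step 7 (proposed desymmetrising condensation). Arm selection may be poor, acetaldehyde may act as donor, and over-condensation can occur. The fallback uses known chemistry, sets out from 12 and comes back at 13, moving the desymmetrisation to the anhydride oxidation level.
- Pinnick oxidation of 12 (NaClO2, NaH2PO4, 2-methylbut-2-ene) gives the tetra-acid 3-(2-{[(1S,2R,3R,5R)-3-{[4-carboxy-3-(carboxymethyl)butanoyl]oxy}-5-(2,2-dimethyl-1,3-dioxan-5-yl)-2-methylcyclopentyl]methoxy}-2-oxoethyl)pentanedioic acid F5.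
- Ac2O closes both glutaric anhydrides to [(1S,2R,3R,5R)-5-(2,2-dimethyl-1,3-dioxan-5-yl)-3-{[2-(2,6-dioxooxan-4-yl)acetyl]oxy}-2-methylcyclopentyl]methyl 2-(2,6-dioxooxan-4-yl)acetate F6.
- The established cinchona-sulfonamide-catalysed enantioselective thiolysis of 3-substituted glutaric anhydrides with benzyl mercaptan gives the bis(hemithioester) with two (3S)-5-(benzylsulfanyl)-3-(carboxymethyl)-5-oxopentanoyl groups on the core of 10, F7.
- Fukuyama reduction (Et3SiH, Pd/C) gives the bis(aldehyde acid) with two (3S)-3-(carboxymethyl)-5-oxopentanoyl groups, F8.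
- Pyrrolidine/propionic acid condensation with acetaldehyde, now at the only enolisable aldehyde of each arm, gives the bis(enal acid) with two (3S,4E)-3-(carboxymethyl)-4-formylhex-4-enoyl groups, F9.
- Thioesterification (EtSH, EDC, DMAP) gives the bis(S-ethyl thioester) with two (3R,4E)-3-[2-(ethylsulfanyl)-2-oxoethyl]-4-formylhex-4-enoyl groups, F10.
- A second Fukuyama reduction gives 13.

**Further compounds**
F1 | step 1 | dimethyl 2-[(3R,4E)-1-oxohex-4-en-3-yl]malonate | COC(=O)C(C(=O)OC)[C@H](CC=O)/C=C/C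
F2 | step 1 | dimethyl 2-[(1S,3RS)-3-methyl-4-oxocyclopentyl]malonate | COC(=O)C(C(=O)OC)[C@H]1CC(C)C(=O)C1
F3 | step 5 | [(1S,2R,3S,5R)-5-(2,2-dimethyl-1,3-dioxan-5-yl)-3-hydroxy-2-methylcyclopentyl]methyl 2-(cyclopent-3-en-1-yl)acetate | O=C(CC1CC=CC1)OC[C@@H]2[C@@H](C)[C@@H](O)C[C@H]2C3COC(C)(C)OC3
F4 | step 5 | [(1S,2R,3S,5R)-5-(2,2-dimethyl-1,3-dioxan-5-yl)-2-methyl-3-(methylsulfonyloxy)cyclopentyl]methyl 2-(cyclopent-3-en-1-yl)acetate | O=C(CC1CC=CC1)OC[C@@H]2[C@@H](C)[C@@H](OS(C)(=O)=O)C[C@H]2C3COC(C)(C)OC3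
F5 | step 7 | 3-(2-{[(1S,2R,3R,5R)-3-{[4-carboxy-3-(carboxymethyl)butanoyl]oxy}-5-(2,2-dimethyl-1,3-dioxan-5-yl)-2-methylcyclopentyl]methoxy}-2-oxoethyl)pentanedioic acid | OC(=O)CC(CC(=O)O)CC(=O)OC[C@@H]1[C@@H](C)[C@H](OC(=O)CC(CC(=O)O)CC(=O)O)C[C@H]1C2COC(C)(C)OC2
F6 | step 7 | [(1S,2R,3R,5R)-5-(2,2-dimethyl-1,3-dioxan-5-yl)-3-{[2-(2,6-dioxooxan-4-yl)acetyl]oxy}-2-methylcyclopentyl]methyl 2-(2,6-dioxooxan-4-yl)acetate | O=C1CC(CC(=O)OC[C@@H]2[C@@H](C)[C@H](OC(=O)CC3CC(=O)OC(=O)C3)C[C@H]2C4COC(C)(C)OC4)CC(=O)O1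
F7 | step 7 | diester of the diol core of 10 carrying two (3S)-5-(benzylsulfanyl)-3-(carboxymethyl)-5-oxopentanoyl groups | O=C(SCc1ccccc1)C[C@@H](CC(=O)O)CC(=O)OC[C@@H]2[C@@H](C)[C@H](OC(=O)C[C@H](CC(=O)O)CC(=O)SCc3ccccc3)C[C@H]2C4COC(C)(C)OC4
F8 | step 7 | diester of the diol core of 10 carrying two (3S)-3-(carboxymethyl)-5-oxopentanoyl groups | O=CC[C@@H](CC(=O)O)CC(=O)OC[C@@H]1[C@@H](C)[C@H](OC(=O)C[C@H](CC(=O)O)CC=O)C[C@H]1C2COC(C)(C)OC2
F9 | step 7 | diester of the diol core of 10 carrying two (3S,4E)-3-(carboxymethyl)-4-formylhex-4-enoyl groups | C/C=C(/C=O)[C@@H](CC(=O)O)CC(=O)OC[C@@H]1[C@@H](C)[C@H](OC(=O)C[C@H](CC(=O)O)/C(C=O)=C\C)C[C@H]1C2COC(C)(C)OC2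
F10 | step 7 | diester of the diol core of 10 carrying two (3R,4E)-3-[2-(ethylsulfanyl)-2-oxoethyl]-4-formylhex-4-enoyl groups | C/C=C(/C=O)[C@@H](CC(=O)SCC)CC(=O)OC[C@@H]1[C@@H](C)[C@H](OC(=O)C[C@H](CC(=O)SCC)/C(C=O)=C\C)C[C@H]1C2COC(C)(C)OC2
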